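In a one-step world, with substrate going to target by a single first-order step, a charge larger by some factor gives target larger by that same factor at each time. Here are the flasks.

| flask | substrate | catalyst | time |
|---|---|---|---|
| cedar | 0.800 M | 0.0640 M |  |
| alder | 2.40 M | 0.0640 M |  |
| birch | 0.800 M | 0.0960 M |  |
| oak | 2.00 M | 0.0640 M | 18 min |

- cedar run (time / min: [target] / M): 1.4: 0.006; 4.2: 0.064; 7.9: 0.198; 13: 0.487; 18: 0.656
- alder run (time / min: [target] / M): 1.4: 0.041; 4.2: 0.591; 7.9: 2.124; 13: 2.170; 18: 2.029
- birch run (time / min: [target] / M): 1.4: 0.008; 4.2: 0.092; 7.9: 0.273; 13: 0.554; 18: 0.673

(scatter of a reading: 0.004 M)

* the power of [catalyst] that the first rate follows, about the charge of the cedar run; measure it at two percent of substrate made into target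
* the power of [substrate] that the first rate follows, about the charge of the cedar run; measure it at two percent of substrate made into target (one fixed amount of target, the same in the runs compared)
* target in the oak run at 18 min, as a share of the substrate charged

- Overall: substrate -> target, with catalyst as catalyst.
- Constant volume, constant temperature.
- Bound and free are read together.
- An order is taken over about fifteen percent of the charge, up and down.

The cedar and alder runs share their catalyst, and alder has 3.00 times the substrate. Yet at 7.9 min alder holds 2.124 M of target against 0.198 M in cedar, a factor of 10.7. You can clear this up by counting doublings, supposing that target breeds target (autocatalysis) at a rate proportional to substrate.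

Alder's target goes from 0.041 M to 0.591 M between 1.4 min and 4.2 min, a growth of 0.953 min⁻¹. Dividing by the charge gives 0.397 M⁻¹ min⁻¹, the breeding constant: growth of target per minute per molar substrate. While substrate stays near its charge, the doubling time is ln(2) over that constant times substrate, so it is 0.727 min in alder and 2.18 min in cedar, slower. Cedar's own readings from 4.2 min to 7.9 min give 2.27 min. On this supposition the charge sits in the exponent: it multiplies the number of doublings in a given time, not the target.

For oak, my own reckoning runs as follows. Alder's fall from 13 min to 18 min reads as a loss of 0.0134 min⁻¹. Treat alder's charge as born at one mean moment and decaying since, which puts that moment at 5.50 min. Oak's doubling time is 0.873 min, longer than alder's, which stretches the moment to 6.60 min in oak. Decay from there to 18 min leaves, by this estimate, 85.8% of oak's charge as target.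

The forecast gives 0.42 and 0.8 for the orders in catalyst and substrate and 86% for oak, reading cedar's early curve thus: “there is a lag, not a simple first rate”.

The flask gives 85.7% for oak, with orders 0.61 in catalyst and 0.85 in substrate. Fitted with the steps below, the residual is 1.2 in units of the scatter, and with the main steps alone it is 71.

    catalyst + substrate ⇌ catalyst-substrate complex (2.844 M⁻¹ min⁻¹, 4.638 min⁻¹)
    catalyst-substrate complex → target + catalyst (0.4152 min⁻¹)
    substrate + target → 2 target (0.4062 M⁻¹ min⁻¹)
    target → decomposed product (0.01296 min⁻¹)

Now put 0.397 M⁻¹ min⁻¹ to birch, whose substrate matches cedar's, so its doubling time is also 2.18 min. If 1.50 times the catalyst gives a seed of target larger by that factor, birch runs ahead by 1.28 min. Birch reaches a quarter of its charge at 6.70 min and cedar at 7.86 min, so birch is earlier by 1.16 min.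

The readings stem from a simulated flask with constants of no real substance, noise included.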